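## Retrosynthetic overview

- The target is reached by global debenzylation of a tribenzyl precursor, which comes from a Mizoroki–Heck union (aryl C7–vinyl bond) of a (2R,3R)-7-bromo-benzodioxane-2-carboxylic acid with the acrylate of benzyl (R)-3-aryl-lactate; the lactate comes from benzyl (R)-glycidate and an aryl Grignard reagent.
- The cis C2/C3 stereocentres come from a syn, carboxylate-directed asymmetric hydrogenation of the C2=C3 bond of a 3-aryl-1,4-benzodioxine-2-carboxylic acid, one oxidation level above the target and removed again by H2.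
- The dioxine ring is closed at C2–C3: in an acyclic catechol O-alkyl/O-acyl diester, the ester enolate carbon on O1 attacks the aroate carbonyl on O4 (anionic O→C aroyl shift, then cyclodehydration).
- Enabling feature: O4–C3(aryl)–C2(O1)–CO2H is a β-oxygenated acid. C2 is the enolisable α-carbon of the C2 carboxyl, C3 is a benzylic O-bearing carbon that can be carried at the acyl level, and the ortho oxygens O1 and O4 of the benzo ring hold C2 and C3 in a 1,6 relationship.
- Ring order: the three benzene rings are bought and the dioxine ring is the only ring made (step 4). Which oxygen carries which carbon is fixed by 4-bromo-2-hydroxybenzaldehyde (OH becomes the O1–C2 ether; CHO becomes O4 by Dakin oxidation).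

Key step: step 4

Assumption: the facial sense of the Ru–BINAP hydrogenation on this new acid cannot be assigned beforehand, so whichever ligand enantiomer delivers the drawn acid is taken, as judged from the first run; benzyl (R)-glycidate is treated as a purchasable building block.

## Route

Step 1
Reactants: 1 4-bromo-2-hydroxybenzaldehyde; 2 tert-butyl bromoacetate
Product: 3 tert-butyl 2-(5-bromo-2-formylphenoxy)acetate
Conditions: K2CO3, DMF, rt
Reagents that add atoms: none
Why: Williamson ether synthesis, in which the phenoxide of 1 should displace bromide from the primary α-bromo ester while the carbonate base at room temperature is too weak to trigger the intramolecular aldol (Rap–Stoermer) closure onto the aldehyde.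

Step 2
Reactants: 3 tert-butyl 2-(5-bromo-2-formylphenoxy)acetate
Product: 5 tert-butyl 2-(5-bromo-2-hydroxyphenoxy)acetate, via aryl formate 4 (not isolated)
Conditions: mCPBA, CH2Cl2, 0 °C → rt; then K2CO3 (cat.), MeOH, 0 °C
Reagents that add atoms: mCPBA (3-chloroperoxybenzoic acid), OOC(=O)c1cccc(Cl)c1
Why: Dakin-type Baeyer–Villiger oxidation, in which the ortho-alkoxy group should make the aryl group migrate so that the formyl carbon is replaced by an oxygen para to bromine, and mild methanolysis of the formate leaves the tert-butyl ester untouched.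

Step 3
Reactants: 5 tert-butyl 2-(5-bromo-2-hydroxyphenoxy)acetate; 6 4-(benzyloxy)-3-methoxybenzoic acid
Product: 7 4-bromo-2-(2-tert-butoxy-2-oxoethoxy)phenyl 4-(benzyloxy)-3-methoxybenzoate
Conditions: DCC, DMAP (cat.), CH2Cl2, 0 °C → rt
Reagents that add atoms: none
Why: Steglich esterification, in which DMAP-catalysed acyl transfer from the O-acylisourea should acylate the only free hydroxyl and so place the aroyl group on the oxygen para to bromine.

Step 4
Reactants: 7 4-bromo-2-(2-tert-butoxy-2-oxoethoxy)phenyl 4-(benzyloxy)-3-methoxybenzoate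
Product: 11 3-[4-(benzyloxy)-3-methoxyphenyl]-7-bromo-1,4-benzodioxine-2-carboxylic acid, via β-keto ester 8 (not isolated), via cyclic hemiketal 9 (not isolated), via benzodioxine tert-butyl ester 10 (not isolated)
Conditions: LiN(SiMe3)2 (2.5 equiv), THF, −78 → 0 °C; TFA quench, evaporate; TFA/CH2Cl2 (1:3), 0 °C → rt
Reagents that add atoms: none
Why: LiN(SiMe3)2 should form the lithium enolate of the aryloxyacetate (the only enolisable position), whose α-carbon attacks the neighbouring aroate carbonyl through a six-membered array and forms the C2–C3 bond; the tetrahedral adduct is the alkoxide of hemiketal 9 and equilibrates with the ring-opened phenolate enolate of β-keto ester 8 (anionic O→C aroyl shift), the thermodynamic sink that drives the Claisen step. Acid should return the material to hemiketal 9, ionise its tertiary benzylic hydroxyl to an oxocarbenium ion stabilised by O4 and the 4-benzyloxyphenyl ring, and after loss of the C2 proton give the push–pull enol ether 10, whose tert-butyl ester TFA then cleaves to acid 11. The closest known reaction types are the Baker–Venkataraman O→C acyl transfer with acid cyclodehydration (flavone synthesis) and the Dieckmann condensation. The dioxine ring closes in a 6-(enolexo)-exo-trig addition. No stereocentre survives the step (8 and 9 are racemic transients), both stereocentres being deferred to the hydrogenation of the C2=C3 bond. The step needs regiocontrol over which catechol oxygen carries C2 and which C3, secured by the O-alkyl/O-acyl pattern of 7 in which the aroyl group can only move to carbon, and it needs dehydration to outrun ester acidolysis so that no β-keto acid can decarboxylate, which the easily ionised hemiketal should secure.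

Step 5
Reactants: 11 3-[4-(benzyloxy)-3-methoxyphenyl]-7-bromo-1,4-benzodioxine-2-carboxylic acid
Product: 12 (2R,3R)-3-[4-(benzyloxy)-3-methoxyphenyl]-7-bromo-2,3-dihydro-1,4-benzodioxine-2-carboxylic acid
Conditions: H2 (50 bar), Ru(OAc)2(BINAP) (2 mol%, whichever enantiomer leads to the 2R,3R acid), Et3N (1 equiv), MeOH, 40 °C
Reagents that add atoms: none
Why: Carboxylate-directed asymmetric hydrogenation of a tetrasubstituted cyclic β-aryl acrylic acid by a divalent ruthenium diphosphine dicarboxylate, in which both hydrogens should be delivered to one face of C2=C3 (syn addition, hence 2-carboxyl and 3-aryl cis) and the chiral ligand selects the face that gives (2R,3R), while the aryl bromide and benzyl ether are inert to this homogeneous catalyst.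

Step 6
Reactants: 13 1-(benzyloxy)-4-bromo-2-methoxybenzene; 14 benzyl (2R)-oxirane-2-carboxylate
Product: 16 benzyl (2R)-3-[4-(benzyloxy)-3-methoxyphenyl]-2-hydroxypropanoate, via arylmagnesium bromide 15 (not isolated)
Conditions: Mg, THF, 40 °C; then CuI (10 mol%), 14, THF, −40 → −20 °C; aq. NH4Cl
Reagents that add atoms: none
Why: Copper-catalysed Grignard opening of a glycidic ester, in which the aryl copper species should attack the unsubstituted epoxide carbon in an SN2 fashion faster than the ester carbonyl at low temperature, so the stereocentre of 14 is carried over untouched as the (R)-α-hydroxy ester.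

Step 7
Reactants: 16 benzyl (2R)-3-[4-(benzyloxy)-3-methoxyphenyl]-2-hydroxypropanoate; 17 acryloyl chloride
Product: 18 benzyl (2R)-2-(acryloyloxy)-3-[4-(benzyloxy)-3-methoxyphenyl]propanoate
Conditions: Et3N, CH2Cl2, −20 → 0 °C
Reagents that add atoms: none
Why: O-acylation of the secondary alcohol by an acid chloride under amine base (esterification), which should not touch the stereocentre.

Step 8
Reactants: 12 (2R,3R)-3-[4-(benzyloxy)-3-methoxyphenyl]-7-bromo-2,3-dihydro-1,4-benzodioxine-2-carboxylic acid; 18 benzyl (2R)-2-(acryloyloxy)-3-[4-(benzyloxy)-3-methoxyphenyl]propanoate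
Product: 19 (2R,3R)-3-[4-(benzyloxy)-3-methoxyphenyl]-7-[(E)-3-{[(2R)-1-(benzyloxy)-3-[4-(benzyloxy)-3-methoxyphenyl]-1-oxopropan-2-yl]oxy}-3-oxoprop-1-en-1-yl]-2,3-dihydro-1,4-benzodioxine-2-carboxylic acid
Conditions: Pd[P(t-Bu)3]2 (5 mol%), Cy2NMe (3 equiv), 1,4-dioxane, 40 °C
Reagents that add atoms: none
Why: Mizoroki–Heck reaction, in which oxidative addition of the aryl bromide to zerovalent palladium, syn insertion of the acrylate and syn β-hydride elimination should give the E-cinnamate, while the hindered amine keeps C2 (present as a non-enolisable ammonium carboxylate) and the lactate centre configurationally intact.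

Step 9
Reactants: 19 (2R,3R)-3-[4-(benzyloxy)-3-methoxyphenyl]-7-[(E)-3-{[(2R)-1-(benzyloxy)-3-[4-(benzyloxy)-3-methoxyphenyl]-1-oxopropan-2-yl]oxy}-3-oxoprop-1-en-1-yl]-2,3-dihydro-1,4-benzodioxine-2-carboxylic acid
Product: 20 (2R,3R)-7-[(E)-3-{[(1R)-1-carboxy-2-(4-hydroxy-3-methoxyphenyl)ethyl]oxy}-3-oxoprop-1-en-1-yl]-3-(4-hydroxy-3-methoxyphenyl)-2,3-dihydro-1,4-benzodioxine-2-carboxylic acid
Conditions: BCl3 (1 M in CH2Cl2, 10 equiv), C6HMe5 (12 equiv), CH2Cl2, −78 → −30 °C; then H2O
Reagents that add atoms: none
Why: Lewis acid debenzylation with pentamethylbenzene as a non-basic cation scavenger, in which the two aryl benzyl ethers and the benzyl ester should be ionised at low temperature and the benzyl cations trapped by Friedel–Crafts alkylation of the scavenger, without base or hydrogen, so that the cinnamate alkene, the ester link, the methyl ethers and the cis stereocentres are left alone.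

## Compound list

1 | 4-bromo-2-hydroxybenzaldehyde | O=Cc1ccc(Br)cc1O | starting material
2 | tert-butyl bromoacetate | BrCC(=O)OC(C)(C)C | starting material
3 | tert-butyl 2-(5-bromo-2-formylphenoxy)acetate | O=Cc1ccc(Br)cc1OCC(=O)OC(C)(C)C | intermediate
4 | tert-butyl 2-[5-bromo-2-(formyloxy)phenoxy]acetate (aryl formate) | O=COc1ccc(Br)cc1OCC(=O)OC(C)(C)C | intermediate
5 | tert-butyl 2-(5-bromo-2-hydroxyphenoxy)acetate | Oc1ccc(Br)cc1OCC(=O)OC(C)(C)C | intermediate
6 | 4-(benzyloxy)-3-methoxybenzoic acid | COc1cc(C(=O)O)ccc1OCc1ccccc1 | starting material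
7 | 4-bromo-2-(2-tert-butoxy-2-oxoethoxy)phenyl 4-(benzyloxy)-3-methoxybenzoate | COc1cc(C(=O)Oc2ccc(Br)cc2OCC(=O)OC(C)(C)C)ccc1OCc1ccccc1 | intermediate
8 | tert-butyl 3-[4-(benzyloxy)-3-methoxyphenyl]-2-(5-bromo-2-hydroxyphenoxy)-3-oxopropanoate (racemic β-keto ester, present as its dilithium salt under base) | COc1cc(C(=O)C(Oc2cc(Br)ccc2O)C(=O)OC(C)(C)C)ccc1OCc1ccccc1 | intermediate
9 | tert-butyl 3-[4-(benzyloxy)-3-methoxyphenyl]-7-bromo-3-hydroxy-2,3-dihydro-1,4-benzodioxine-2-carboxylate (cyclic hemiketal, racemic diastereomer mixture) | COc1cc(C2(O)Oc3ccc(Br)cc3OC2C(=O)OC(C)(C)C)ccc1OCc1ccccc1 | intermediate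
10 | tert-butyl 3-[4-(benzyloxy)-3-methoxyphenyl]-7-bromo-1,4-benzodioxine-2-carboxylate | COc1cc(C2=C(C(=O)OC(C)(C)C)Oc3cc(Br)ccc3O2)ccc1OCc1ccccc1 | intermediate
11 | 3-[4-(benzyloxy)-3-methoxyphenyl]-7-bromo-1,4-benzodioxine-2-carboxylic acid | COc1cc(C2=C(C(=O)O)Oc3cc(Br)ccc3O2)ccc1OCc1ccccc1 | intermediate
12 | (2R,3R)-3-[4-(benzyloxy)-3-methoxyphenyl]-7-bromo-2,3-dihydro-1,4-benzodioxine-2-carboxylic acid (cis) | Brc1ccc2c(c1)O[C@@H](C(=O)O)[C@@H](c1ccc(OCc3ccccc3)c(OC)c1)O2 | intermediate
13 | 1-(benzyloxy)-4-bromo-2-methoxybenzene | COc1cc(Br)ccc1OCc1ccccc1 | starting material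
14 | benzyl (2R)-oxirane-2-carboxylate (benzyl (R)-glycidate) | O=C(OCc1ccccc1)[C@H]1CO1 | starting material
15 | [4-(benzyloxy)-3-methoxyphenyl]magnesium bromide | COc1cc([Mg]Br)ccc1OCc1ccccc1 | intermediate
16 | benzyl (2R)-3-[4-(benzyloxy)-3-methoxyphenyl]-2-hydroxypropanoate | COc1cc(C[C@@H](O)C(=O)OCc2ccccc2)ccc1OCc1ccccc1 | intermediate
17 | acryloyl chloride | C=CC(=O)Cl | starting material
18 | benzyl (2R)-2-(acryloyloxy)-3-[4-(benzyloxy)-3-methoxyphenyl]propanoate | COc1cc(C[C@@H](OC(=O)C=C)C(=O)OCc2ccccc2)ccc1OCc1ccccc1 | intermediate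
19 | (2R,3R)-3-[4-(benzyloxy)-3-methoxyphenyl]-7-[(E)-3-{[(2R)-1-(benzyloxy)-3-[4-(benzyloxy)-3-methoxyphenyl]-1-oxopropan-2-yl]oxy}-3-oxoprop-1-en-1-yl]-2,3-dihydro-1,4-benzodioxine-2-carboxylic acid | COc1cc(C[C@@H](OC(=O)/C=C/c2ccc3c(c2)O[C@@H](C(=O)O)[C@@H](c2ccc(OCc4ccccc4)c(OC)c2)O3)C(=O)OCc2ccccc2)ccc1OCc1ccccc1 | intermediate
20 | (2R,3R)-7-[(E)-3-{[(1R)-1-carboxy-2-(4-hydroxy-3-methoxyphenyl)ethyl]oxy}-3-oxoprop-1-en-1-yl]-3-(4-hydroxy-3-methoxyphenyl)-2,3-dihydro-1,4-benzodioxine-2-carboxylic acid (CNP0171229.1) | COc1cc(C[C@@H](OC(=O)/C=C/c2ccc3c(c2)O[C@@H](C(=O)O)[C@@H](c2ccc(O)c(OC)c2)O3)C(=O)O)ccc1O | target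

## Step count and risks

Total step count: 9. Longest linear sequence: 7 (steps 1, 2, 3, 4, 5, 8, 9).

Steps most likely to fail:

**Step 5.** The tetrasubstituted push–pull C2=C3 bond may turn over too slowly on the ruthenium catalyst, or the two faces may be poorly discriminated. The fallback sets out from 11. Directed syn-hydrogenation with the achiral catalyst [Ir(cod)(PCy3)(py)]PF6 (H2, CH2Cl2) should give the racemic cis acid, that is 12 together with its mirror image (2S,3S)-3-[4-(benzyloxy)-3-methoxyphenyl]-7-bromo-2,3-dihydro-1,4-benzodioxine-2-carboxylic acid F4. Classical resolution by crystallisation with 1-phenylethylamine should give the 1-phenylethylammonium salt of 12 F5; the amine is used as whichever enantiomer makes this salt the less soluble one. Acidification returns the route at 12.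

**Step 4.** The enolate may be acylated on oxygen or between molecules instead of through the six-membered array, the β-keto ester may fragment by retro-Claisen attack, or the acid stage may protodecarboxylate the push–pull acid. The fallback sets out from 5 and 6, makes the C2–C3 bond intermolecularly and then closes the ring through O4–C3.
- Phenol 5 is silylated (TBSCl, imidazole, DMF) to tert-butyl 2-[5-bromo-2-(tert-butyldimethylsilyloxy)phenoxy]acetate F1.
- Acid 6 is converted with (COCl)2 and cat. DMF into 4-(benzyloxy)-3-methoxybenzoyl chloride F2.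
- The lithium enolate of F1 (LiN(SiMe3)2, 2.2 equiv, THF, −78 °C) is C-acylated by F2 in a crossed Claisen condensation to tert-butyl 3-[4-(benzyloxy)-3-methoxyphenyl]-2-[5-bromo-2-(tert-butyldimethylsilyloxy)phenoxy]-3-oxopropanoate F3.
- Desilylation with Et3N·3HF returns the route at 8 (in equilibrium with 9), which the acid stage of step 4 takes on to 11. If protodecarboxylation is the problem, a separate cat. TsOH dehydration to isolated 10 followed by TMSOTf/2,6-lutidine ester cleavage is used instead.

**Step 9.** The Lewis acid may ionise the benzylic C3–O4 bond once the para-oxygen is free (ring opening and reclosure with loss of the cis relationship), the benzyl ester may cleave incompletely, or benzyl cations may alkylate the electron-rich rings. The fallback removes the benzyl groups before any stereocentre or the union exists and sets out from 11 and 18.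
- BCl3/C6HMe5 on 11, where C3 is still sp2, should give 7-bromo-3-(4-hydroxy-3-methoxyphenyl)-1,4-benzodioxine-2-carboxylic acid F6.
- Hydrogenation as in step 5 should give (2R,3R)-7-bromo-3-(4-hydroxy-3-methoxyphenyl)-2,3-dihydro-1,4-benzodioxine-2-carboxylic acid F7.
- BCl3/C6HMe5 on 18 should give (2R)-2-(acryloyloxy)-3-(4-hydroxy-3-methoxyphenyl)propanoic acid F8.
- A protecting-group-free Mizoroki–Heck reaction of F7 with F8 (Pd[P(t-Bu)3]2, Cy2NMe 5 equiv, 1,4-dioxane, 40 °C) comes back to the route at 20.

Further compounds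
F1 | step 4 | tert-butyl 2-[5-bromo-2-(tert-butyldimethylsilyloxy)phenoxy]acetate | CC(C)(C)[Si](C)(C)Oc1ccc(Br)cc1OCC(=O)OC(C)(C)C
F2 | step 4 | 4-(benzyloxy)-3-methoxybenzoyl chloride | COc1cc(C(=O)Cl)ccc1OCc1ccccc1
F3 | step 4 | tert-butyl 3-[4-(benzyloxy)-3-methoxyphenyl]-2-[5-bromo-2-(tert-butyldimethylsilyloxy)phenoxy]-3-oxopropanoate | COc1cc(C(=O)C(Oc2cc(Br)ccc2O[Si](C)(C)C(C)(C)C)C(=O)OC(C)(C)C)ccc1OCc1ccccc1
F4 | step 5 | (2S,3S)-3-[4-(benzyloxy)-3-methoxyphenyl]-7-bromo-2,3-dihydro-1,4-benzodioxine-2-carboxylic acid | Brc1ccc2c(c1)O[C@H](C(=O)O)[C@H](c1ccc(OCc3ccccc3)c(OC)c1)O2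
F5 | step 5 | 1-phenylethylammonium (2R,3R)-3-[4-(benzyloxy)-3-methoxyphenyl]-7-bromo-2,3-dihydro-1,4-benzodioxine-2-carboxylate (amine stereocentre left unspecified in the SMILES) | Brc1ccc2c(c1)O[C@@H](C(=O)[O-])[C@@H](c1ccc(OCc3ccccc3)c(OC)c1)O2.CC([NH3+])c1ccccc1
F6 | step 9 | 7-bromo-3-(4-hydroxy-3-methoxyphenyl)-1,4-benzodioxine-2-carboxylic acid | COc1cc(C2=C(C(=O)O)Oc3cc(Br)ccc3O2)ccc1O
F7 | step 9 | (2R,3R)-7-bromo-3-(4-hydroxy-3-methoxyphenyl)-2,3-dihydro-1,4-benzodioxine-2-carboxylic acid | Brc1ccc2c(c1)O[C@@H](C(=O)O)[C@@H](c1ccc(O)c(OC)c1)O2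
F8 | step 9 | (2R)-2-(acryloyloxy)-3-(4-hydroxy-3-methoxyphenyl)propanoic acid | COc1cc(C[C@@H](OC(=O)C=C)C(=O)O)ccc1O
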